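**Plan**
1. Retrosynthesis: after removal of two MOM ethers, the five-membered ring of the indenone is cut at C1–C2 and C3–C3a. This gives bromoaldehyde 5 (ring A with the C1 formyl group) and diarylalkyne 11 (C2≡C3 carrying ring C with its benzoyl group and the 2,6-dimethoxyphenyl ring).
2. Enabling feature: in the cyclopentadienone ring (C1 carbonyl, C2=C3, C3a, C7a) fused to ring A, C1 is an aryl carbonyl ortho to C3a and C2=C3 is a fully arylated double bond. This is the retron of an ortho-halobenzaldehyde/alkyne [3+2] annulation, and the donor 2,6-dimethoxyphenyl ring at C3 against the acyl-bearing ring C at C2 orients the alkyne.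
3. Hidden dimer: rings A and C carry the same oxygen/methyl pattern, with a one-carbon unit next to the methoxy group and the carbon bearing the 2,6-dimethoxyphenyl ring next to the phenol oxygen. So 11 is also cut back to 5 (alkyne carbon by homologation, aryl–alkyne bond by Sonogashira coupling, aryl–carbonyl bond by aryllithium acylation).
4. Forward order: rings A and C come from 4-methoxy-3-methylphenol 1 (bromination, MOM ether, ortho-lithiation/formylation to 5). Part of 5 is taken on to 11, then 5 and 11 close the five-membered ring in the only ring-forming step, and acid frees the two phenols.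
5. Stereochemistry: the target has no stereocentre and no open-chain double bond, so none has to be set.

Key step: step 7

Assumption: rotation about the hindered aryl–indenone and aryl–carbonyl bonds is not specified in the target and is left uncontrolled; compounds 1, 7 and 9 are taken as purchasable.

**Step 1**
Reactants: 1 4-methoxy-3-methylphenol
Product: 2 2-bromo-4-methoxy-5-methylphenol
Conditions: NBS (1.0 equiv), MeCN, 0 °C
Reagents that add atoms: N-bromosuccinimide (NBS), O=C1CCC(=O)N1Br
Why: Electrophilic aromatic bromination directed by the free phenol, whose para position is blocked by OMe and whose other ortho position is flanked by the methyl group, so the open ortho carbon (also para to CH3) should be attacked.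

**Step 2**
Reactants: 2 2-bromo-4-methoxy-5-methylphenol
Product: 3 1-bromo-5-methoxy-2-(methoxymethoxy)-4-methylbenzene
Conditions: MOMCl, i-Pr2NEt, CH2Cl2, 0 °C → rt
Reagents that add atoms: chloromethyl methyl ether (MOMCl), COCCl
Why: O-Alkylation of the phenol gives an acetal protecting group that should withstand the organolithium and basic palladium steps and leave with dilute acid at the end.

**Step 3**
Reactants: 3 1-bromo-5-methoxy-2-(methoxymethoxy)-4-methylbenzene
Product: 5 2-bromo-6-methoxy-3-(methoxymethoxy)-5-methylbenzaldehyde, via aryllithium 4 (not isolated)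
Conditions: LiN(i-Pr)2, THF, −78 °C; DMF, −78 °C → rt; H2O
Reagents that add atoms: N,N-dimethylformamide (DMF), CN(C)C=O
Why: Directed ortho metalation removes the one ring hydrogen flanked by Br and OMe (as in the lithiation of 3-bromoanisole at C2), the ortho-bromoaryllithium should be stable to LiBr loss at −78 °C, and formylation with DMF follows.

**Step 4**
Reactants: 5 2-bromo-6-methoxy-3-(methoxymethoxy)-5-methylbenzaldehyde
Product: 6 2-bromo-3-ethynyl-4-methoxy-1-(methoxymethoxy)-5-methylbenzene
Conditions: dimethyl (1-diazo-2-oxopropyl)phosphonate, K2CO3, MeOH, 0 °C → rt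
Reagents that add atoms: dimethyl (1-diazo-2-oxopropyl)phosphonate (Ohira–Bestmann reagent), COP(=O)(OC)C(=[N+]=[N-])C(C)=O
Why: Seyferth–Gilbert homologation in the Ohira–Bestmann form converts the aldehyde into the terminal alkyne under mild K2CO3/MeOH conditions that should leave the aryl bromide and the MOM ether untouched.

**Step 5**
Reactants: 6 2-bromo-3-ethynyl-4-methoxy-1-(methoxymethoxy)-5-methylbenzene; 7 2-iodo-1,3-dimethoxybenzene
Product: 8 2-bromo-3-[(2,6-dimethoxyphenyl)ethynyl]-4-methoxy-1-(methoxymethoxy)-5-methylbenzene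
Conditions: PdCl2(PPh3)2 (5 mol %), CuI (10 mol %), Et3N, DMF, 60 °C
Reagents that add atoms: none
Why: Sonogashira coupling, in which oxidative addition at the C–I bond of 7 should be much faster than at the di-ortho-substituted, electron-rich C–Br bond of 6 and 8, so the bromide is kept for step 6.

**Step 6**
Reactants: 8 2-bromo-3-[(2,6-dimethoxyphenyl)ethynyl]-4-methoxy-1-(methoxymethoxy)-5-methylbenzene; 9 2,6-dimethoxybenzoyl chloride
Product: 11 (2,6-dimethoxyphenyl){2-[(2,6-dimethoxyphenyl)ethynyl]-3-methoxy-6-(methoxymethoxy)-4-methylphenyl}methanone, via aryllithium 10 (not isolated)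
Conditions: n-BuLi (1.05 equiv), THF, −78 °C; then added to 9 (1.5 equiv) in THF, −78 → 0 °C
Reagents that add atoms: none
Why: Bromine–lithium exchange gives an aryllithium stabilised by the neighbouring OMOM group, and nucleophilic acyl substitution on the aroyl chloride should stop at the ketone because the tetra-ortho-substituted benzophenone is too hindered for a second addition.

**Step 7**
Reactants: 5 2-bromo-6-methoxy-3-(methoxymethoxy)-5-methylbenzaldehyde (1.5 equiv); 11 (2,6-dimethoxyphenyl){2-[(2,6-dimethoxyphenyl)ethynyl]-3-methoxy-6-(methoxymethoxy)-4-methylphenyl}methanone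
Product: 12 2-[2-(2,6-dimethoxybenzoyl)-6-methoxy-3-(methoxymethoxy)-5-methylphenyl]-3-(2,6-dimethoxyphenyl)-7-methoxy-4-(methoxymethoxy)-6-methyl-1H-inden-1-one
Conditions: Pd(OAc)2 (10 mol %), NaOAc, n-Bu4NCl, DMF, 100 °C
Reagents that add atoms: none
Why: Zerovalent palladium formed from Pd(OAc)2 inserts into the C–Br bond of 5, the arylpalladium bromide adds syn across the alkyne of 11 so that the ring A carbon bonds to the alkyne carbon bearing the 2,6-dimethoxyphenyl ring (C3–C3a) and palladium sits on the carbon bearing ring C, this alkenylpalladium adds to the ortho formyl group (C1–C2), and β-hydride elimination from the palladium alkoxide gives the ketone and HPdBr, which NaOAc returns to zerovalent palladium. The closest known reaction is the Larock indenone synthesis, the palladium-catalysed annulation of ortho-bromo- or ortho-iodobenzaldehydes with internal diarylalkynes. The five-membered ring closes by 5-exo-trig attack of the alkenyl–palladium carbon on the aldehyde carbonyl, the whole event being a [3+2] annulation. No stereocentre is formed. The selectivity needed is the orientation of alkyne insertion, and three substrate features should secure it: the donor 2,6-dimethoxyphenyl ring polarises the alkyne so that the migrating aryl group bonds to its carbon, the bulkier ring C (OMe and aroyl in the ortho positions) prefers the carbon next to palladium, and the ortho benzoyl oxygen can hold palladium there in a six-membered chelate. Neither alkyne aryl ring has an ortho hydrogen, which should shut off palladium 1,4-shifts and C–H arylation side paths.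

**Step 8**
Reactants: 12 2-[2-(2,6-dimethoxybenzoyl)-6-methoxy-3-(methoxymethoxy)-5-methylphenyl]-3-(2,6-dimethoxyphenyl)-7-methoxy-4-(methoxymethoxy)-6-methyl-1H-inden-1-one
Product: 13 acredinone A, 2-[2-(2,6-dimethoxybenzoyl)-3-hydroxy-6-methoxy-5-methylphenyl]-3-(2,6-dimethoxyphenyl)-4-hydroxy-7-methoxy-6-methyl-1H-inden-1-one
Conditions: 3 M HCl, MeOH/THF, 50 °C
Reagents that add atoms: none
Why: Acid-catalysed acetal cleavage should remove both MOM ethers, while the aryl methyl ethers, both ketones and the indenone double bond are stable to dilute HCl in methanol.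

**Compound list**
1 | 4-methoxy-3-methylphenol | COc1ccc(O)cc1C | starting material
2 | 2-bromo-4-methoxy-5-methylphenol | COc1cc(Br)c(O)cc1C | intermediate
3 | 1-bromo-5-methoxy-2-(methoxymethoxy)-4-methylbenzene | COCOc1cc(C)c(OC)cc1Br | intermediate
4 | [2-bromo-6-methoxy-3-(methoxymethoxy)-5-methylphenyl]lithium | COCOc1cc(C)c(OC)c([Li])c1Br | intermediate
5 | 2-bromo-6-methoxy-3-(methoxymethoxy)-5-methylbenzaldehyde | COCOc1cc(C)c(OC)c(C=O)c1Br | intermediate
6 | 2-bromo-3-ethynyl-4-methoxy-1-(methoxymethoxy)-5-methylbenzene | COCOc1cc(C)c(OC)c(C#C)c1Br | intermediate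
7 | 2-iodo-1,3-dimethoxybenzene | COc1cccc(OC)c1I | starting material
8 | 2-bromo-3-[(2,6-dimethoxyphenyl)ethynyl]-4-methoxy-1-(methoxymethoxy)-5-methylbenzene | COCOc1cc(C)c(OC)c(C#Cc2c(OC)cccc2OC)c1Br | intermediate
9 | 2,6-dimethoxybenzoyl chloride | COc1cccc(OC)c1C(Cl)=O | starting material
10 | {2-[(2,6-dimethoxyphenyl)ethynyl]-3-methoxy-6-(methoxymethoxy)-4-methylphenyl}lithium | COCOc1cc(C)c(OC)c(C#Cc2c(OC)cccc2OC)c1[Li] | intermediate
11 | (2,6-dimethoxyphenyl){2-[(2,6-dimethoxyphenyl)ethynyl]-3-methoxy-6-(methoxymethoxy)-4-methylphenyl}methanone | COCOc1cc(C)c(OC)c(C#Cc2c(OC)cccc2OC)c1C(=O)c1c(OC)cccc1OC | intermediate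
12 | 2-[2-(2,6-dimethoxybenzoyl)-6-methoxy-3-(methoxymethoxy)-5-methylphenyl]-3-(2,6-dimethoxyphenyl)-7-methoxy-4-(methoxymethoxy)-6-methyl-1H-inden-1-one | COc1cccc(OC)c1C(=O)c1c(OCOC)cc(C)c(OC)c1C1=C(c2c(OC)cccc2OC)c2c(OCOC)cc(C)c(OC)c2C1=O | intermediate
13 | acredinone A | COc1cccc(OC)c1C(=O)c1c(O)cc(C)c(OC)c1C1=C(c2c(OC)cccc2OC)c2c(O)cc(C)c(OC)c2C1=O | target

**Total step count:** 8
**Longest linear sequence:** 8 steps (1 → 2 → 3 → 5 → 6 → 8 → 11 → 12 → 13); compound 5 also enters step 7 directly as the second fragment.

**Steps most likely to fail**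

Step 7. The alkyne insertion may be slow on the tetra-ortho-substituted alkyne or may run partly in the wrong orientation, and the ortho ketone oxygen may attack the palladium-activated alkyne instead. The fallback sets out from 8 and returns at 12. It replaces the planar ketone by a much bulkier sp3 group without a carbonyl oxygen and adjusts the oxidation level afterwards. Bromine–lithium exchange of 8 (n-BuLi, THF, −78 °C) and addition to 2,6-dimethoxybenzaldehyde should give the racemic carbinol F1. Silylation (TBSOTf, 2,6-lutidine, CH2Cl2) gives the silyl ether F2. Annulation of F2 with 5 under the step 7 conditions should place the larger CH(OTBS)Ar-bearing ring next to palladium and give the indenone silyl ether F3. n-Bu4NF in THF then frees the indenone carbinol F4, and Dess–Martin periodinane (NaHCO3, CH2Cl2) oxidises it to 12; the carbinol stereocentre is erased in this oxidation.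

Step 6. Carbon–carbon bond formation between two di-ortho-substituted partners may be incomplete, with the aryllithium lost to protonation or to butylation by the 1-bromobutane formed. The fallback sets out from 8 and returns at 11 with the polarity of the ketone synthesis reversed. Aryllithium 10, made as before, is quenched with the small electrophile methyl chloroformate to give the methyl ester F5. The easily made (2,6-dimethoxyphenyl)lithium F6 (1,3-dimethoxybenzene, n-BuLi, THF, 0 °C → rt) is then added in excess to F5 (THF, 0 °C → rt). The hindered ketone 11 should again resist a second addition.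

Step 5. Oxidative addition at the electron-rich, hindered C–I bond may be slow, so that oxidative dimerisation of the alkyne or insertion into the C–Br bond competes. The fallback sets out from 5 and returns at 8, with the hindered aryl ring now used as the nucleophile. Corey–Fuchs olefination of 5 (CBr4, PPh3, CH2Cl2, 0 °C) gives the dibromoalkene F7. Suzuki coupling with 2,6-dimethoxyphenylboronic acid at the less hindered bromide, the one trans to the ring (Pd2(dba)3, tri(2-furyl)phosphine, K3PO4, dioxane/H2O, 60 °C), gives the (Z)-bromoalkene F8. Anti elimination of HBr (t-BuOK, THF) then gives 8.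

**Further compounds**
F1 | step 7 | carbinol, (2,6-dimethoxyphenyl){2-[(2,6-dimethoxyphenyl)ethynyl]-3-methoxy-6-(methoxymethoxy)-4-methylphenyl}methanol (racemic) | COCOc1cc(C)c(OC)c(C#Cc2c(OC)cccc2OC)c1C(O)c1c(OC)cccc1OC
F2 | step 7 | silyl ether, tert-butyl[(2,6-dimethoxyphenyl){2-[(2,6-dimethoxyphenyl)ethynyl]-3-methoxy-6-(methoxymethoxy)-4-methylphenyl}methoxy]dimethylsilane (racemic) | COCOc1cc(C)c(OC)c(C#Cc2c(OC)cccc2OC)c1C(O[Si](C)(C)C(C)(C)C)c1c(OC)cccc1OC
F3 | step 7 | indenone silyl ether, 2-[2-{[tert-butyl(dimethyl)silyl]oxy(2,6-dimethoxyphenyl)methyl}-6-methoxy-3-(methoxymethoxy)-5-methylphenyl]-3-(2,6-dimethoxyphenyl)-7-methoxy-4-(methoxymethoxy)-6-methyl-1H-inden-1-one (racemic) | COc1cccc(OC)c1C(O[Si](C)(C)C(C)(C)C)c1c(OCOC)cc(C)c(OC)c1C1=C(c2c(OC)cccc2OC)c2c(OCOC)cc(C)c(OC)c2C1=O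
F4 | step 7 | indenone carbinol, 2-[2-{(2,6-dimethoxyphenyl)(hydroxy)methyl}-6-methoxy-3-(methoxymethoxy)-5-methylphenyl]-3-(2,6-dimethoxyphenyl)-7-methoxy-4-(methoxymethoxy)-6-methyl-1H-inden-1-one (racemic) | COc1cccc(OC)c1C(O)c1c(OCOC)cc(C)c(OC)c1C1=C(c2c(OC)cccc2OC)c2c(OCOC)cc(C)c(OC)c2C1=O
F5 | step 6 | methyl ester, methyl 2-[(2,6-dimethoxyphenyl)ethynyl]-3-methoxy-6-(methoxymethoxy)-4-methylbenzoate | COCOc1cc(C)c(OC)c(C#Cc2c(OC)cccc2OC)c1C(=O)OC
F6 | step 6 | (2,6-dimethoxyphenyl)lithium | [Li]c1c(OC)cccc1OC
F7 | step 5 | dibromoalkene, 2-bromo-3-(2,2-dibromoethenyl)-4-methoxy-1-(methoxymethoxy)-5-methylbenzene | COCOc1cc(C)c(OC)c(C=C(Br)Br)c1Br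
F8 | step 5 | (Z)-bromoalkene, 2-bromo-3-[(Z)-2-bromo-2-(2,6-dimethoxyphenyl)ethenyl]-4-methoxy-1-(methoxymethoxy)-5-methylbenzene | COCOc1cc(C)c(OC)c(/C=C(/c2c(OC)cccc2OC)Br)c1Br
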